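**Plan**
- Retrosynthetic cuts, in order: the C4′–OH bond (enolate hydroxylation); the C3′–O bond (the tertiary C3 hydroxyl is tied back onto the enol carbon as a cyclic vinylogous ester); the C3–O bond together with a C4–I bond (iodoetherification); C3=C4 (ring-closing metathesis); C5–O (allylic etherification); C2–C3 (isopropenyl addition); C1–C2′ (allylation of the dione).
- Forward: the six-membered dione ring is bought; the chain is joined C2′–C1, then C2–C3, then O–C5; the oxolene ring closes by metathesis; the pyran ring closes in the key step and is reopened with hydroxide; the C4′ oxygen comes last.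
- Enabling feature: in the oxolane (O1, C2–C5) the tertiary C3–OH is cis to the C2 methylene C1, whose other end is C2′ of the enolised cyclohexane-1,3-dione. The enol oxygen on C3′ is six atoms from C3 (O–C3′=C2′–C1–C2–C3) and can reach a C3=C4 alkene only on the face that carries C1.
- Stereochemistry: C2 from a Sharpless kinetic resolution; C5 from the Ir/phosphoramidite catalyst (2,5-trans); C3 from the tether (cis ring fusion); C4′ from a camphor-derived oxaziridine; the E alkene from geranial.

Key step: step 12

Numbering: oxolane O1, C2 (bears the CH2 group C1), C3 (CH3, OH), C4, C5 (alkenyl); dione ring C1′ (C=O), C2′ (bears C1), C3′ (enol carbon), C4′ (carbinol). Enolised 1,3-diones are drawn as one tautomer.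
Assumption 1: the (Ra,R,R)-phosphoramidite is taken to direct the alkoxide to the allyl face that gives the (R)-ether, as it does with (E)-cinnamyl carbonates; if the sense is opposite for the dienyl carbonate, the mirror-image ligand is used.
Assumption 2: one of the two (camphorsulfonyl)oxaziridine antipodes is taken to favour 4′S on this ring enolate; that antipode is the one used.

Step 1
Reactants: 1 cyclohexane-1,3-dione; 2 allyl acetate
Product: 3 2-allylcyclohexane-1,3-dione
Conditions: 1 (1.5 equiv), Pd(PPh3)4 (2 mol%), DBU (1.0 equiv), toluene, 80 °C; dilute HCl work-up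
Reagents that add atoms: none
Why: Tsuji–Trost allylation, in which the allyl complex formed from 2 and zerovalent palladium is captured at C2 of the soft dione enolate, any O-allyl enol ether re-ionises and funnels to the C-allyl product, and the excess of 1 limits double allylation.

Step 2
Reactants: 3 2-allylcyclohexane-1,3-dione
Product: 4 3-methoxy-2-(prop-2-en-1-yl)cyclohex-2-en-1-one
Conditions: HC(OMe)3 (1.5 equiv), MeOH, p-TsOH (5 mol%), rt
Reagents that add atoms: trimethyl orthoformate, COC(OC)OC; methanol, CO
Why: acid-catalysed enol etherification of the symmetrical dione (the orthoformate takes up the water) gives one vinylogous methyl ester, which masks the acidic, nucleophilic enol through steps 3–10.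

Step 3
Reactants: 4 3-methoxy-2-(prop-2-en-1-yl)cyclohex-2-en-1-one
Product: 6 (2-methoxy-6-oxocyclohex-1-en-1-yl)acetaldehyde, via diol 5 (not isolated)
Conditions: OsO4 (2 mol%), NaIO4 (4 equiv), 2,6-lutidine (2 equiv), dioxane/H2O 3:1, rt
Reagents that add atoms: sodium periodate, [Na+].[O-]I(=O)(=O)=O; osmium tetroxide, O=[Os](=O)(=O)=O
Why: Lemieux–Johnson oxidation, in which OsO4 dihydroxylates the isolated terminal alkene in preference to the tetrasubstituted, acceptor-conjugated enol ether alkene and NaIO4 cleaves diol 5 and regenerates OsO4.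

Step 4
Reactants: 6 (2-methoxy-6-oxocyclohex-1-en-1-yl)acetaldehyde; 7 isopropenylmagnesium bromide
Product: 8 racemic 2-(2-hydroxy-3-methylbut-3-en-1-yl)-3-methoxycyclohex-2-en-1-one
Conditions: 7 (1.2 equiv), THF, −78 °C; H2O quench at −78 °C
Reagents that add atoms: none
Why: Grignard 1,2-addition at low temperature is selective for the aldehyde over the much less electrophilic vinylogous ester carbonyl, the new carbinol centre forms racemic, and the alkoxide is kept from adding to C3′ by the 5-endo-trig geometry.

Step 5
Reactants: 8 racemic 2-(2-hydroxy-3-methylbut-3-en-1-yl)-3-methoxycyclohex-2-en-1-one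
Product: 9 2-[(2S)-2-hydroxy-3-methylbut-3-en-1-yl]-3-methoxycyclohex-2-en-1-one
Conditions: Ti(OiPr)4 (10 mol%), D-(−)-diisopropyl tartrate (15 mol%), tBuOOH (0.6 equiv), 4 Å molecular sieves, CH2Cl2, −20 °C; stopped at slightly more than half conversion
Reagents that add atoms: none
Why: Sharpless kinetic resolution of a secondary allylic alcohol, in which the D-(−)-tartrate catalyst epoxidises the (R)-enantiomer much faster (erythro epoxy alcohol, removed by chromatography) and should leave the (S)-alcohol, which fixes C2.

Step 6
Reactants: 10 geranial; 11 triethyl phosphonoacetate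
Product: 12 ethyl (2E,4E)-5,9-dimethyldeca-2,4,8-trienoate
Conditions: NaH (1.1 equiv), THF, 0 °C; then 10, 0 °C to rt
Reagents that add atoms: none
Why: Horner–Wadsworth–Emmons olefination of an enal with a stabilised phosphonate anion should give the (2E)-dienoate and leaves the (4E) geometry of geranial untouched.

Step 7
Reactants: 12 ethyl (2E,4E)-5,9-dimethyldeca-2,4,8-trienoate
Product: 13 (2E,4E)-5,9-dimethyldeca-2,4,8-trien-1-ol
Conditions: iBu2AlH (2.2 equiv), CH2Cl2, −78 °C; aq. KNaC4H4O6 work-up
Reagents that add atoms: none
Why: iBu2AlH reduces the conjugated ester by 1,2-addition to the primary dienol without touching the alkenes.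

Step 8
Reactants: 13 (2E,4E)-5,9-dimethyldeca-2,4,8-trien-1-ol
Product: 14 tert-butyl (2E,4E)-5,9-dimethyldeca-2,4,8-trien-1-yl carbonate
Conditions: Boc2O (1.2 equiv), DMAP (10 mol%), CH2Cl2, 0 °C to rt
Reagents that add atoms: di-tert-butyl dicarbonate, CC(C)(C)OC(=O)OC(=O)OC(C)(C)C
Why: DMAP-catalysed acylation of the primary alcohol gives the tert-butyl carbonate, whose leaving group releases only the poorly nucleophilic tert-butoxide in the iridium step.

Step 9
Reactants: 9 2-[(2S)-2-hydroxy-3-methylbut-3-en-1-yl]-3-methoxycyclohex-2-en-1-one; 14 tert-butyl (2E,4E)-5,9-dimethyldeca-2,4,8-trien-1-yl carbonate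
Product: 16 3-methoxy-2-[(2S)-2-{[(3R,4E)-5,9-dimethyldeca-1,4,8-trien-3-yl]oxy}-3-methylbut-3-en-1-yl]cyclohex-2-en-1-one, via copper alkoxide 15 (not isolated)
Conditions: LiN(SiMe3)2 (1.0 equiv), THF, −78 to 0 °C; CuI (1.0 equiv); then 14 (1.3 equiv), [Ir(cod)Cl]2 (2 mol%), (Ra,R,R)-O,O′-(1,1′-binaphthyl-2,2′-diyl) N,N-bis(1-phenylethyl)phosphoramidite (4 mol%), THF, rt
Reagents that add atoms: none
Why: iridium-catalysed allylic etherification with a monovalent copper alkoxide, in which the Ir–phosphoramidite complex ionises 14 and the soft alkoxide 15 attacks the internal allyl terminus to give the branched bis-allylic ether, the new (R) centre being set by the ligand (catalyst control over the existing C2 centre), as in the known route from chiral secondary allylic alkoxides to 2,5-dihydrofuran precursors.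

Step 10
Reactants: 16 bis-allylic ether
Product: 17 2-{[(2S,5S)-5-[(1E)-2,6-dimethylhepta-1,5-dien-1-yl]-3-methyl-2,5-dihydrofuran-2-yl]methyl}-3-methoxycyclohex-2-en-1-one (2,5-trans)
Conditions: second-generation Grubbs catalyst (5 mol%), CH2Cl2 (0.005 M), 40 °C
Reagents that add atoms: none
Why: ring-closing metathesis, in which the catalyst loads on the vinyl group and closes onto the isopropenyl alkene to the five-membered trisubstituted alkene, whereas closure onto either trisubstituted side-chain alkene would need a cyclopropene or a trans-cycloheptene; the two stereocentres are untouched.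

Step 11
Reactants: 17 methyl enol ether of the 2,5-trans dihydrofuran
Product: 18 2-{[(2S,5S)-5-[(1E)-2,6-dimethylhepta-1,5-dien-1-yl]-3-methyl-2,5-dihydrofuran-2-yl]methyl}-3-hydroxycyclohex-2-en-1-one
Conditions: 2 M aq. NaOH/1,4-dioxane 1:1, 70 °C, Ar; then 0 °C, aq. NaH2PO4 to pH 5–6; used at once
Reagents that add atoms: sodium hydroxide, [Na+].[OH-]
Why: base hydrolysis of a vinylogous ester by addition–elimination of hydroxide at C3′, driven by formation of the dione enolate and chosen because the doubly allylic C5–O bond would not survive the usual acidic hydrolysis.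

Step 12
Reactants: 18 2,5-trans 3-methyl-2,5-dihydrofuran carrying the enolised dione on C1
Product: 19 (2S,3R,4R,5S)-iodo tricycle (oxolane numbering): oxolane cis-fused across C2–C3 to a dihydropyran whose ring oxygen sits on C3 and which is fused to the cyclohex-2-enone; iodine on C4 trans to the C3–O bond
Conditions: I2 (2 equiv), NaHCO3 (3 equiv), dry MeCN, 0 °C, dark; aq. Na2S2O3 work-up
Reagents that add atoms: iodine, II
Why: NaHCO3 converts the dione (about as acidic as acetic acid) into its enolate, and iodine adds reversibly to the alkenes, either directly or by transfer from a transient C2′ iodide of the enolate. Only the iodonium ion on C3=C4 has a nucleophile in reach: the enolate oxygen opens it at the tertiary carbon anti to iodine, which is the known iodoetherification of 2-alkenyl-1,3-diones through the enol oxygen, the ether counterpart of iodolactonisation. The dihydropyran closes 6-exo-trig with respect to C3=C4, in preference to 7-endo attack at C4 and to C-alkylation at C2′, which would give a cyclobutane. C3 is set by the tether, since a five/six fusion across C2–C3 can only be cis and the new C3–O bond therefore lies on the face of C1; C4 is set by the stereospecific anti addition, which puts iodine trans to that oxygen. Regioselectivity rests on Markovnikov opening at the tertiary C3 and the six-membered closure, and chemoselectivity over the two trisubstituted side-chain alkenes rests on the reversibility of iodine addition in a dry, non-nucleophilic solvent where those alkenes have no internal nucleophile. The 2,5-trans arrangement only requires the iodonium ion to sit on the face of the C5 side chain, which costs rate but not selectivity.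

Step 13
Reactants: 19 iodo tricycle
Product: 20 (2S,3S,5R)-tricycle (oxolane numbering): the cyclic vinylogous ester 19 with CH2 at C4
Conditions: Bu3SnH (3 equiv, 0.5 M), (PhSe)2 (10 mol%), Et3B (0.2 equiv), air, toluene, 0 °C
Reagents that add atoms: none
Why: radical-chain reduction of the secondary iodide, in which PhSeH formed in the flask transfers hydrogen to the C4 radical fast enough to outrun 3-exo attack on the neighbouring alkene (vinyl shift) and β-scission of the C3–O bond.

Step 14
Reactants: 20 tricyclic vinylogous ester
Product: 21 3-hydroxy-2-{[(2S,3S,5R)-5-[(1E)-2,6-dimethylhepta-1,5-dien-1-yl]-3-hydroxy-3-methyloxolan-2-yl]methyl}cyclohex-2-en-1-one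
Conditions: 2 M aq. NaOH/1,4-dioxane 1:1, 80 °C, Ar; then 0 °C, aq. NaH2PO4 to pH 6; used at once
Reagents that add atoms: sodium hydroxide, [Na+].[OH-]
Why: vinylogous saponification, in which hydroxide adds to C3′ and the tertiary alkoxide leaves (C3′–O cleavage, not C3–O), so the C3–O bond and its configuration are kept and the irreversible formation of the dione enolate drives the opening.

Step 15
Reactants: 21 hydroxy dione
Product: 22 2-{[(2S,3S,5R)-5-[(1E)-2,6-dimethylhepta-1,5-dien-1-yl]-3-methyl-3-(trimethylsilyloxy)oxolan-2-yl]methyl}-3-(trimethylsilyloxy)cyclohex-2-en-1-one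
Conditions: TMSCl (3 equiv), imidazole (4 equiv), CH2Cl2, 0 °C to rt; pentane, filtration, no aqueous work-up; used crude
Reagents that add atoms: chlorotrimethylsilane, C[Si](C)(C)Cl
Why: silylation of the tertiary alcohol and of the enol removes both acidic protons and turns the dione into an O-silyl vinylogous ester whose ring CH2 next to the carbonyl is the only site left for deprotonation.

Step 16
Reactants: 22 bis(trimethylsilyl) ether
Product: 25 target CNP0194047.1 (4S)-3,4-dihydroxy-2-{[(2S,3S,5R)-5-[(1E)-2,6-dimethylhepta-1,5-dien-1-yl]-3-hydroxy-3-methyloxolan-2-yl]methyl}cyclohex-2-en-1-one, via lithium enolate 23 (not isolated), via hydroxylated bis-silyl ether 24 (not isolated)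
Conditions: LiN(iPr)2 (1.2 equiv), THF, −78 °C; (camphorsulfonyl)oxaziridine (1.5 equiv, enantiomer giving the 4′S product), −78 to −40 °C; AcOH (1.2 equiv); then citric acid (cat.), MeOH, 0 °C
Reagents that add atoms: (camphorsulfonyl)oxaziridine (the structure does not show its hand), CC1(C)C2CCC13CS(=O)(=O)N4OC34C2
Why: Stork–Danheiser-type kinetic deprotonation of the 3-silyloxy enone gives the cross-conjugated enolate 23, which takes up oxygen from the N-sulfonyloxaziridine (Davis oxidation) on the face chosen by the camphor-derived reagent because the existing stereocentres are remote; mild acidic methanolysis then removes both silyl groups, and since the dione is symmetrical once desilylated the hydroxylated carbon is C4′ whichever α-position was deprotonated.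

**Compound list**
1 | cyclohexane-1,3-dione | O=C1CCCC(=O)C1 | starting material
2 | allyl acetate | C=CCOC(C)=O | starting material
3 | 2-allylcyclohexane-1,3-dione (enol form) | C=CCC1=C(O)CCCC1=O | intermediate
4 | 3-methoxy-2-(prop-2-en-1-yl)cyclohex-2-en-1-one | C=CCC1=C(OC)CCCC1=O | intermediate
5 | 2-(2,3-dihydroxypropyl)-3-methoxycyclohex-2-en-1-one (racemic, not isolated) | OCC(O)CC1=C(OC)CCCC1=O | intermediate
6 | (2-methoxy-6-oxocyclohex-1-en-1-yl)acetaldehyde | O=CCC1=C(OC)CCCC1=O | intermediate
7 | isopropenylmagnesium bromide | C=C(C)[Mg]Br | starting material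
8 | racemic 2-(2-hydroxy-3-methylbut-3-en-1-yl)-3-methoxycyclohex-2-en-1-one | C=C(C)C(O)CC1=C(OC)CCCC1=O | intermediate
9 | 2-[(2S)-2-hydroxy-3-methylbut-3-en-1-yl]-3-methoxycyclohex-2-en-1-one | C=C(C)[C@@H](O)CC1=C(OC)CCCC1=O | intermediate
10 | geranial, (2E)-3,7-dimethylocta-2,6-dienal | CC(C)=CCC/C(C)=C/C=O | starting material
11 | triethyl phosphonoacetate | CCOC(=O)CP(=O)(OCC)OCC | starting material
12 | ethyl (2E,4E)-5,9-dimethyldeca-2,4,8-trienoate | CC(C)=CCC/C(C)=C/C=C/C(=O)OCC | intermediate
13 | (2E,4E)-5,9-dimethyldeca-2,4,8-trien-1-ol | CC(C)=CCC/C(C)=C/C=C/CO | intermediate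
14 | tert-butyl (2E,4E)-5,9-dimethyldeca-2,4,8-trien-1-yl carbonate | CC(C)=CCC/C(C)=C/C=C/COC(=O)OC(C)(C)C | intermediate
15 | copper alkoxide of 9 (monovalent copper, not isolated) | C=C(C)[C@@H](O[Cu])CC1=C(OC)CCCC1=O | intermediate
16 | 3-methoxy-2-[(2S)-2-{[(3R,4E)-5,9-dimethyldeca-1,4,8-trien-3-yl]oxy}-3-methylbut-3-en-1-yl]cyclohex-2-en-1-one | CC(C)=CCC/C(C)=C/[C@@H](C=C)O[C@@H](CC1=C(OC)CCCC1=O)C(C)=C | intermediate
17 | 2-{[(2S,5S)-5-[(1E)-2,6-dimethylhepta-1,5-dien-1-yl]-3-methyl-2,5-dihydrofuran-2-yl]methyl}-3-methoxycyclohex-2-en-1-one | CC(C)=CCC/C(C)=C/[C@H]1C=C(C)[C@H](CC2=C(OC)CCCC2=O)O1 | intermediate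
18 | 2-{[(2S,5S)-5-[(1E)-2,6-dimethylhepta-1,5-dien-1-yl]-3-methyl-2,5-dihydrofuran-2-yl]methyl}-3-hydroxycyclohex-2-en-1-one (key-step precursor) | CC(C)=CCC/C(C)=C/[C@H]1C=C(C)[C@H](CC2=C(O)CCCC2=O)O1 | intermediate
19 | (2S,3R,4R,5S)-iodo tricycle, enol ether oxygen on C3, iodine on C4 (key-step product) | CC(C)=CCC/C(C)=C/[C@H]1[C@@H](I)[C@]2(C)OC3=C(C[C@@H]2O1)C(=O)CCC3 | intermediate
20 | (2S,3S,5R)-tricyclic vinylogous ester, CH2 at C4 | CC(C)=CCC/C(C)=C/[C@H]1C[C@]2(C)OC3=C(C[C@@H]2O1)C(=O)CCC3 | intermediate
21 | 3-hydroxy-2-{[(2S,3S,5R)-5-[(1E)-2,6-dimethylhepta-1,5-dien-1-yl]-3-hydroxy-3-methyloxolan-2-yl]methyl}cyclohex-2-en-1-one | CC(C)=CCC/C(C)=C/[C@H]1C[C@](C)(O)[C@H](CC2=C(O)CCCC2=O)O1 | intermediate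
22 | bis(trimethylsilyl) ether of 21 (tertiary O–Si and enol O–Si) | CC(C)=CCC/C(C)=C/[C@H]1C[C@](C)(O[Si](C)(C)C)[C@H](CC2=C(O[Si](C)(C)C)CCCC2=O)O1 | intermediate
23 | lithium enolate of 22 (cross-conjugated, not isolated) | CC(C)=CCC/C(C)=C/[C@H]1C[C@](C)(O[Si](C)(C)C)[C@H](CC2=C(O[Si](C)(C)C)CCC=C2O[Li])O1 | intermediate
24 | (6S)-6-hydroxy derivative of 22 (cyclohexenone numbering, not isolated) | CC(C)=CCC/C(C)=C/[C@H]1C[C@](C)(O[Si](C)(C)C)[C@H](CC2=C(O[Si](C)(C)C)CC[C@H](O)C2=O)O1 | intermediate
25 | CNP0194047.1, (4S)-3,4-dihydroxy-2-{[(2S,3S,5R)-5-[(1E)-2,6-dimethylhepta-1,5-dien-1-yl]-3-hydroxy-3-methyloxolan-2-yl]methyl}cyclohex-2-en-1-one | CC(C)=CCC/C(C)=C/[C@H]1C[C@](C)(O)[C@H](CC2=C(O)[C@@H](O)CCC2=O)O1 | target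

**Count**
Total steps: 16. Longest linear sequence: 13 (steps 1–5 and 9–16, from cyclohexane-1,3-dione); the geranial branch (steps 6–8) joins at step 9.

**Steps most likely to fail**

Step 16. The enolate carbon is far from every existing stereocentre, so facial discrimination rests on the reagent alone and may be poor; the silyl enol ether may also be lost to the amide base before deprotonation. Fallback: setting out from 22, the same enolate 23 would be oxidised with racemic trans-3-phenyl-2-(phenylsulfonyl)oxaziridine, without reagent control. This gives 24 together with its C4′ epimer, the (6R)-hydroxy bis-silyl ether F1. The same methanolysis then gives 25 and the 4′-epimer of the target F2, which are diastereomers and would be separated by preparative reversed-phase HPLC. The route is rejoined at 25; reagent control is traded for separation.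

Step 9. The hindered, functionalised alkoxide may capture the iridium allyl complex slowly, attack the wrong allyl terminus, or add to C3′ of its own vinylogous ester; the catalyst may also fail to override the C2 centre. Fallback: setting out from 9 and dienol 13 (carbonate 14 is bypassed), a gold-catalysed dehydrative SN2′ alkoxylation would join the fragments under neutral conditions, with no metal alkoxide ([1,3-bis(2,6-diisopropylphenyl)imidazol-2-ylidene]AuCl/AgClO4, cationic monovalent gold, CH2Cl2, rt). It gives 16 mixed with its epimer at the bis-allylic carbon, the (3S)-ether F3. Ring-closing metathesis of the mixture as in step 10 gives 17 and its 2,5-cis isomer, the (2S,5R)-dihydrofuran F4, which is removed by chromatography. The route is rejoined at 17.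

Step 14. Addition of hydroxide to the fully substituted C3′ with a tertiary alkoxide as leaving group may be too slow, and the hydroxy dione may close back to 20 on acidification. Fallback: setting out from 20, iBu2AlH (CH2Cl2, −78 °C) reduces the C1′ carbonyl to the allylic alcohol F5. Dilute aqueous oxalic acid then hydrolyses the enol ether with allylic transposition (Stork–Danheiser sequence), which cleaves the C3′–O bond and gives the 2-substituted cyclohex-2-enone F6 with the free C3 hydroxyl. Nucleophilic epoxidation (H2O2, NaOH, MeOH) gives the epoxy ketone F7, and isomerisation of the α,β-epoxy ketone with Pd(PPh3)4/dppe (toluene, 80 °C) gives the 1,3-dione 21, where the route is rejoined.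

**Further compounds**
F1 | step 16 | (6R)-6-hydroxy epimer of 24 | CC(C)=CCC/C(C)=C/[C@H]1C[C@](C)(O[Si](C)(C)C)[C@H](CC2=C(O[Si](C)(C)C)CC[C@@H](O)C2=O)O1
F2 | step 16 | 4′-epimer of the target, (4R) | CC(C)=CCC/C(C)=C/[C@H]1C[C@](C)(O)[C@H](CC2=C(O)[C@H](O)CCC2=O)O1
F3 | step 9 | (3S)-epimer of ether 16 at the bis-allylic carbon | CC(C)=CCC/C(C)=C/[C@H](C=C)O[C@@H](CC1=C(OC)CCCC1=O)C(C)=C
F4 | step 9 | (2S,5R)-2,5-cis isomer of dihydrofuran 17 | CC(C)=CCC/C(C)=C/[C@@H]1C=C(C)[C@H](CC2=C(OC)CCCC2=O)O1
F5 | step 14 | allylic alcohol from 1,2-reduction of 20 (mixture at the new carbinol) | CC(C)=CCC/C(C)=C/[C@H]1C[C@]2(C)OC3=C(C[C@@H]2O1)C(O)CCC3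
F6 | step 14 | 2-{[(2S,3S,5R)-5-[(1E)-2,6-dimethylhepta-1,5-dien-1-yl]-3-hydroxy-3-methyloxolan-2-yl]methyl}cyclohex-2-en-1-one | CC(C)=CCC/C(C)=C/[C@H]1C[C@](C)(O)[C@H](CC2=CCCCC2=O)O1
F7 | step 14 | 2,3-epoxy ketone of F6 (mixture at the epoxide) | CC(C)=CCC/C(C)=C/[C@H]1C[C@](C)(O)[C@H](CC23OC2CCCC3=O)O1
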